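**Retrosynthetic overview**
- The target comes from a Mislow–Evans [2,3] shift of an anti-11-hydroxy-12-phenylthio-13Z allyl sulfide; this moves oxygen to C14 and creates the 12E alkene.
- Key disconnection (C13–C14, then C11–C12, one pot): C14 of a (3Z,6Z)-nonadienyl carbamate is used as a chiral α-oxygenated carbanion (a carbinol carbon with reversed polarity). It is joined to (E)-2-(phenylthio)vinyl-9-BBN (C12–C13) and to the C1–C11 cyclopropyl-lactone aldehyde by lithiation–borylation–allylation.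
- The C1–C11 aldehyde comes from acetal hydrolysis, ring-closing metathesis, esterification, hydroxyl-directed Simmons–Smith cyclopropanation and Brown allylation of fumaraldehyde mono(dimethyl acetal).
- Ring order: cyclopropane first, eight-membered lactone second.
- Stereocontrol: C7 from the allylation, C8/C10 relayed from C7, C11/C12 from the C14–B centre through the chair, C14–O by 1,3-transfer.

Assumption: atoms carry the oxylipin numbering (lactone C=O = C1, terminal CH3 = C22), and the SMILES is read as 4Z,12E,16Z,19Z and 7R,8R,10R,11R,14S.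

**Route**

Step 1
Reactants: 1 (E)-4,4-dimethoxybut-2-enal; 2 B-allyldiisopinocampheylborane of the (−)-α-pinene series (1 M in pentane)
Product: 4 (2E,4R)-1,1-dimethoxyhepta-2,6-dien-4-ol, via borinate ester 3 (not isolated)
Conditions: 2 (1.2 equiv), Et2O, −78 °C, 2 h; then NaOH, H2O2, 0 °C → rt
Reagents that add atoms: none
Why: Brown allylboration through a closed chair transition state, in which the isopinocampheyl groups of the (−)-α-pinene series deliver allyl to the Re face of the aldehyde (the sense that gives (R)-1-phenylbut-3-en-1-ol from benzaldehyde) with 1,2-addition only, which sets C7 as R.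

Step 2
Reactants: 4 (2E,4R)-1,1-dimethoxyhepta-2,6-dien-4-ol
Product: 5 (1R)-1-[(1R,2R)-2-(dimethoxymethyl)cyclopropyl]but-3-en-1-ol
Conditions: Et2Zn (3 equiv), CH2I2 (3 equiv), CH2Cl2, −15 → 0 °C
Reagents that add atoms: diiodomethane (ICI)
Why: Hydroxyl-directed Simmons–Smith (Furukawa) cyclopropanation, in which the zinc alkoxide delivers CH2 to the allylic E-alkene on the face syn to oxygen in the conformer whose carbinol C–H eclipses the double bond (minimal A(1,3) strain), giving the syn product with C8 and C10 both R while the remote terminal alkene reacts much more slowly.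

Step 3
Reactants: 5 (1R)-1-[(1R,2R)-2-(dimethoxymethyl)cyclopropyl]but-3-en-1-ol; 6 pent-4-enoyl chloride
Product: 7 (1R)-1-[(1R,2R)-2-(dimethoxymethyl)cyclopropyl]but-3-en-1-yl pent-4-enoate
Conditions: Et3N, DMAP (cat.), CH2Cl2, 0 °C → rt
Reagents that add atoms: none
Why: DMAP-catalysed acylation of a secondary alcohol by an acid chloride, with no change at any stereocentre.

Step 4
Reactants: 7 (1R)-1-[(1R,2R)-2-(dimethoxymethyl)cyclopropyl]but-3-en-1-yl pent-4-enoate
Product: 8 (5Z,8R)-8-[(1R,2R)-2-(dimethoxymethyl)cyclopropyl]-3,4,7,8-tetrahydro-2H-oxocin-2-one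
Conditions: benzylidene[1,3-bis(2,4,6-trimethylphenyl)imidazolidin-2-ylidene]dichloro(tricyclohexylphosphine)ruthenium (second-generation Grubbs catalyst, 10 mol%), CH2Cl2 (1 mM), 40 °C
Reagents that add atoms: none
Why: Ring-closing metathesis of the two terminal alkenes with loss of ethene closes the eight-membered lactone, whose ring size enforces the 4Z alkene, and the branched carbinol substituent helps the ester reach the cyclising conformation at high dilution.

Step 5
Reactants: 8 (5Z,8R)-8-[(1R,2R)-2-(dimethoxymethyl)cyclopropyl]-3,4,7,8-tetrahydro-2H-oxocin-2-one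
Product: 9 (1R,2R)-2-[(2R,4Z)-8-oxo-3,6,7,8-tetrahydro-2H-oxocin-2-yl]cyclopropane-1-carbaldehyde
Conditions: Amberlyst-15 (cat.), acetone/H2O (20:1), rt
Reagents that add atoms: water (O)
Why: Mild acid-catalysed acetal hydrolysis unmasks the C11 aldehyde without touching the lactone, the ring alkene or the trans-cyclopropane, which is already the more stable arrangement.

Step 6
Reactants: 10 (3Z,6Z)-nona-3,6-dien-1-ol; 11 N,N-diisopropylcarbamoyl chloride
Product: 12 (3Z,6Z)-nona-3,6-dien-1-yl N,N-diisopropylcarbamate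
Conditions: Et3N, CH2Cl2, reflux, 24 h
Reagents that add atoms: none
Why: Carbamoylation of the primary alcohol installs the Hoppe carbamate that later directs and stabilises α-lithiation.

Step 7
Reactants: 13 ethynylmagnesium bromide; 14 S-phenyl benzenethiosulfonate
Product: 15 ethynyl phenyl sulfide
Conditions: 13 (0.5 M in THF, 2.5 equiv), 14 added at −78 °C, → 0 °C; aq NH4Cl; distillation
Reagents that add atoms: none
Why: Electrophilic sulfenylation of an alkynyl Grignard reagent by a thiosulfonate with benzenesulfinate as leaving group, the excess of acetylide keeping bis-sulfenylation low.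

Step 8
Reactants: 15 ethynyl phenyl sulfide; 16 9-borabicyclo[3.3.1]nonane (9-BBN-H)
Product: 17 9-[(E)-2-(phenylsulfanyl)ethenyl]-9-borabicyclo[3.3.1]nonane
Conditions: 15 (2 equiv), 16 (1 equiv), THF, 0 °C → rt; volatiles and excess 15 removed in vacuo; residue taken up in Et2O and used directly
Reagents that add atoms: none
Why: Syn hydroboration of a terminal heteroatom-substituted alkyne, in which the bulky dialkylborane places boron on the unhindered terminal carbon (also the carbon made nucleophilic by sulfur lone-pair donation) and cis addition of B–H gives the E-alkenylborane.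

Step 9
Reactants: 12 (3Z,6Z)-nona-3,6-dien-1-yl N,N-diisopropylcarbamate; 17 9-[(E)-2-(phenylsulfanyl)ethenyl]-9-borabicyclo[3.3.1]nonane; 9 (1R,2R)-2-[(2R,4Z)-8-oxo-3,6,7,8-tetrahydro-2H-oxocin-2-yl]cyclopropane-1-carbaldehyde
Product: 22 anti-11-hydroxy-12-(phenylsulfanyl)-13Z coupling product (11S,12R), via lithiated carbamate 18 (not isolated), via boronate complex 19 (not isolated), via allylborane 20 (not isolated), via borinate ester 21 (not isolated)
Conditions: 12 (1.5 equiv), (−)-sparteine (1.5 equiv), sec-butyllithium (1.4 equiv), Et2O, −78 °C, 5 h; 17 (1.6 equiv, Et2O), −78 °C, 1 h; 9 (1.0 equiv), −78 → −20 °C, 3 h; then HOCH2CH2NH2, rt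
Reagents that add atoms: none
Why: Proposed new method: Hoppe deprotonation with sec-butyllithium/(−)-sparteine removes the pro-S hydrogen so that C14 reacts as a configurationally stable α-oxygenated carbanion (18, S), borane 17 traps it with retention to give 19, the β-thiovinyl group migrates from boron to carbon with inversion as the carbamate leaves (C13–C14 bond; 20, R), and 20 adds to aldehyde 9 through a chair transition state with the C15 chain axial and the phenylthio group equatorial, which transfers the C14 chirality to C11 and C12 (11S,12R, hydroxyl and sulfur anti) and gives the 13Z alkene; the closest known reaction type is the lithiation–borylation–allylation of alkyl carbamates with B-vinyl- and B-(2-silylvinyl)-9-BBN reagents, and only the sulfur substituent on the vinylborane is untested.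

Step 10
Reactants: 22 anti-11-hydroxy-12-(phenylsulfanyl)-13Z coupling product (11S,12R)
Product: 25 target CNP0319393.3, via sulfoxide 23 (not isolated), via sulfenate ester 24 (not isolated)
Conditions: mCPBA (1.0 equiv), NaHCO3, CH2Cl2, −78 °C, 30 min; then P(OMe)3 (5 equiv), MeOH, −78 → 25 °C, 12 h
Reagents that add atoms: mCPBA (O=C(OO)c1cccc(Cl)c1)
Why: Sulfide oxidation is far faster than alkene epoxidation at −78 °C, and the allylic sulfoxide undergoes the Mislow–Evans [2,3]-sigmatropic shift through the conformer with H-12 inside (A(1,3) strain with the 13Z alkene), so oxygen is delivered to C14 on the face that carried sulfur (C14 becomes S), the new 12,13-alkene is E, and trimethyl phosphite traps sulfenate 24 to release the diol.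

**Compound list**

1 | (E)-4,4-dimethoxybut-2-enal (fumaraldehyde mono(dimethyl acetal)) | COC(OC)/C=C/C=O | starting material
2 | B-allyldiisopinocampheylborane, (−)-α-pinene series (isopinocampheyl groups corresponding to (+)-isopinocampheol) | C=CCB([C@H]1C[C@H]2C[C@@H]([C@@H]1C)C2(C)C)[C@H]1C[C@H]2C[C@@H]([C@@H]1C)C2(C)C | starting material
3 | diisopinocampheylborinate ester of 4 | C=CC[C@@H](OB([C@H]1C[C@H]2C[C@@H]([C@@H]1C)C2(C)C)[C@H]1C[C@H]2C[C@@H]([C@@H]1C)C2(C)C)/C=C/C(OC)OC | intermediate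
4 | (2E,4R)-1,1-dimethoxyhepta-2,6-dien-4-ol | C=CC[C@@H](O)/C=C/C(OC)OC | intermediate
5 | (1R)-1-[(1R,2R)-2-(dimethoxymethyl)cyclopropyl]but-3-en-1-ol | COC(OC)[C@@H]1C[C@H]1[C@H](O)CC=C | intermediate
6 | pent-4-enoyl chloride | C=CCCC(Cl)=O | starting material
7 | (1R)-1-[(1R,2R)-2-(dimethoxymethyl)cyclopropyl]but-3-en-1-yl pent-4-enoate | COC(OC)[C@@H]1C[C@H]1[C@H](OC(=O)CCC=C)CC=C | intermediate
8 | (5Z,8R)-8-[(1R,2R)-2-(dimethoxymethyl)cyclopropyl]-3,4,7,8-tetrahydro-2H-oxocin-2-one | COC(OC)[C@@H]1C[C@H]1[C@H]1C/C=C\CCC(=O)O1 | intermediate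
9 | (1R,2R)-2-[(2R,4Z)-8-oxo-3,6,7,8-tetrahydro-2H-oxocin-2-yl]cyclopropane-1-carbaldehyde | O=C[C@@H]1C[C@H]1[C@H]1C/C=C\CCC(=O)O1 | intermediate
10 | (3Z,6Z)-nona-3,6-dien-1-ol | CC/C=C\C/C=C\CCO | starting material
11 | N,N-diisopropylcarbamoyl chloride | CC(C)N(C(C)C)C(Cl)=O | starting material
12 | (3Z,6Z)-nona-3,6-dien-1-yl N,N-diisopropylcarbamate | CC/C=C\C/C=C\CCOC(=O)N(C(C)C)C(C)C | intermediate
13 | ethynylmagnesium bromide | C#C[Mg]Br | starting material
14 | S-phenyl benzenethiosulfonate | O=S(=O)(Sc1ccccc1)c1ccccc1 | starting material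
15 | ethynyl phenyl sulfide (phenylthioacetylene) | C#CSc1ccccc1 | intermediate
16 | 9-borabicyclo[3.3.1]nonane (9-BBN-H) | B1C2CCCC1CCC2 | starting material
17 | 9-[(E)-2-(phenylsulfanyl)ethenyl]-9-borabicyclo[3.3.1]nonane | c1ccc(cc1)S/C=C/B1C2CCCC1CCC2 | intermediate
18 | (1S,3Z,6Z)-1-lithionona-3,6-dien-1-yl N,N-diisopropylcarbamate (as its (−)-sparteine complex) | CC/C=C\C/C=C\C[C@H]([Li])OC(=O)N(C(C)C)C(C)C | intermediate
19 | lithium {(1S,3Z,6Z)-1-[(diisopropylcarbamoyl)oxy]nona-3,6-dien-1-yl}[(E)-2-(phenylsulfanyl)ethenyl]-9-borabicyclo[3.3.1]nonan-9-uide | CC/C=C\C/C=C\C[C@H]([B-]1(/C=C/Sc2ccccc2)C2CCCC1CCC2)OC(=O)N(C(C)C)C(C)C.[Li+] | intermediate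
20 | 9-[(1E,3R,5Z,8Z)-1-(phenylsulfanyl)undeca-1,5,8-trien-3-yl]-9-borabicyclo[3.3.1]nonane | CC/C=C\C/C=C\C[C@@H](B1C2CCCC1CCC2)/C=C/Sc1ccccc1 | intermediate
21 | O-(9-borabicyclo[3.3.1]nonan-9-yl) derivative (borinate ester) of 22 | CC/C=C\C/C=C\C/C=C\[C@@H](Sc1ccccc1)[C@@H](OB1C2CCCC1CCC2)[C@@H]1C[C@H]1[C@H]1C/C=C\CCC(=O)O1 | intermediate
22 | (5Z,8R)-8-{(1R,2R)-2-[(1S,2R,3Z,6Z,9Z)-1-hydroxy-2-(phenylsulfanyl)dodeca-3,6,9-trien-1-yl]cyclopropyl}-3,4,7,8-tetrahydro-2H-oxocin-2-one | CC/C=C\C/C=C\C/C=C\[C@@H](Sc1ccccc1)[C@@H](O)[C@@H]1C[C@H]1[C@H]1C/C=C\CCC(=O)O1 | intermediate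
23 | S-oxide of 22 (12-phenylsulfinyl compound, both sulfur epimers) | CC/C=C\C/C=C\C/C=C\[C@@H](S(=O)c1ccccc1)[C@@H](O)[C@@H]1C[C@H]1[C@H]1C/C=C\CCC(=O)O1 | intermediate
24 | 14-O-benzenesulfenate of the target (11R,12E,14S) | CC/C=C\C/C=C\C[C@H](OSc1ccccc1)/C=C/[C@@H](O)[C@@H]1C[C@H]1[C@H]1C/C=C\CCC(=O)O1 | intermediate
25 | (5Z,8R)-8-{(1R,2R)-2-[(1R,2E,4S,6Z,9Z)-1,4-dihydroxydodeca-2,6,9-trien-1-yl]cyclopropyl}-3,4,7,8-tetrahydro-2H-oxocin-2-one (CNP0319393.3) | CC/C=C\C/C=C\C[C@H](O)/C=C/[C@@H](O)[C@@H]1C[C@H]1[C@H]1C/C=C\CCC(=O)O1 | target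

**Step count and risks**

Total: 10 steps. Longest linear sequence: 7 steps (1 → 4 → 5 → 7 → 8 → 9 → 22 → 25).

Most likely to fail, in order:

1. Step 9. The risks are competing deprotonation of 12 at the doubly allylic C18, the untested β-thiovinylborane (regiochemistry of step 8, 1,3-boron shift in 20), and incomplete Z-selectivity. The fallback sets out from 12 (with 9) and comes back at 25. It keeps the carbanion at C14 but uses silicon and an anti oxygen transposition, which needs the enantiomeric carbanion and an E-allylsilane.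
   - 12 is lithiated with sec-butyllithium/(+)-sparteine (Et2O, −78 °C) and trapped with (E)-2-(trimethylsilyl)vinylboronic acid pinacol ester; MgBr2·OEt2 and warming drive the 1,2-shift to the isolable (S)-allylboronic pinacol ester F1.
   - F1 is activated as its borinic ester (n-butyllithium, then trifluoroacetic anhydride, −78 °C) and added to 9 through the chair with the α-substituent equatorial, giving the (E)-anti-β-hydroxy allylsilane F2.
   - Epoxidation with VO(acac)2 and tert-butyl hydroperoxide, directed by the C11 hydroxyl and anti to silicon, gives the epoxysilane F3; acid-induced anti (Peterson-type) elimination of F3 opens the epoxide and delivers 25.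

2. Step 4. The risk is oligomerisation in place of closure of the eight-membered ring. The fallback sets out from 5 and comes back at 8, closing the ring by C–O bond formation.
   - 5 is silylated (Et3SiCl, imidazole) to the triethylsilyl ether F4.
   - Ozonolysis (O3, CH2Cl2, −78 °C; PPh3) gives the aldehyde F5.
   - A Z-selective Wittig reaction with the ylide from (3-carboxypropyl)triphenylphosphonium bromide (NaN(SiMe3)2, THF, −78 °C) gives the silyloxy acid F6.
   - Bu4NF gives the hydroxy acid F7, and Yamaguchi lactonisation (2,4,6-trichlorobenzoyl chloride, Et3N; then DMAP, toluene, high dilution) gives 8.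

3. Step 2. The risks are a modest syn:anti ratio for an E-allylic alcohol and competing cyclopropanation of the terminal alkene. The fallback sets out from 1 and comes back at 5, building the cyclopropane under reagent control before the allyl group is present.
   - 1 is reduced (NaBH4, MeOH, 0 °C) to the allylic alcohol F8.
   - Charette cyclopropanation gives the cyclopropylmethanol F9. It uses Zn(CH2I)2·DME and (4S,5S)-2-butyl-N,N,N′,N′-tetramethyl-1,3,2-dioxaborolane-4,5-dicarboxamide, the ligand enantiomer that converts cinnamyl alcohol into the (1R,2R)-cyclopropylmethanol.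
   - Dess–Martin oxidation gives the aldehyde F10, and Brown allylation of F10 with 2 (Re-face addition, as in step 1) gives 5.

**Further compounds**

F1 | step 9 | 2-[(1E,3S,5Z,8Z)-1-(trimethylsilyl)undeca-1,5,8-trien-3-yl]-4,4,5,5-tetramethyl-1,3,2-dioxaborolane | CC/C=C\C/C=C\C[C@H](B1OC(C)(C)C(C)(C)O1)/C=C/[Si](C)(C)C
F2 | step 9 | (5Z,8R)-8-{(1R,2R)-2-[(1S,2R,3E,6Z,9Z)-1-hydroxy-2-(trimethylsilyl)dodeca-3,6,9-trien-1-yl]cyclopropyl}-3,4,7,8-tetrahydro-2H-oxocin-2-one | CC/C=C\C/C=C\C/C=C/[C@@H]([Si](C)(C)C)[C@@H](O)[C@@H]1C[C@H]1[C@H]1C/C=C\CCC(=O)O1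
F3 | step 9 | (5Z,8R)-8-{(1R,2R)-2-[(1S,2S)-1-hydroxy-2-{(2R,3S)-3-[(2Z,5Z)-octa-2,5-dien-1-yl]oxiran-2-yl}-2-(trimethylsilyl)ethyl]cyclopropyl}-3,4,7,8-tetrahydro-2H-oxocin-2-one | CC/C=C\C/C=C\C[C@@H]1O[C@H]1[C@@H]([Si](C)(C)C)[C@@H](O)[C@@H]1C[C@H]1[C@H]1C/C=C\CCC(=O)O1
F4 | step 4 | triethyl{[(1R)-1-[(1R,2R)-2-(dimethoxymethyl)cyclopropyl]but-3-en-1-yl]oxy}silane | COC(OC)[C@@H]1C[C@H]1[C@H](O[Si](CC)(CC)CC)CC=C
F5 | step 4 | (3R)-3-[(1R,2R)-2-(dimethoxymethyl)cyclopropyl]-3-[(triethylsilyl)oxy]propanal | COC(OC)[C@@H]1C[C@H]1[C@H](O[Si](CC)(CC)CC)CC=O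
F6 | step 4 | (4Z,7R)-7-[(1R,2R)-2-(dimethoxymethyl)cyclopropyl]-7-[(triethylsilyl)oxy]hept-4-enoic acid | COC(OC)[C@@H]1C[C@H]1[C@H](O[Si](CC)(CC)CC)C/C=C\CCC(=O)O
F7 | step 4 | (4Z,7R)-7-[(1R,2R)-2-(dimethoxymethyl)cyclopropyl]-7-hydroxyhept-4-enoic acid | COC(OC)[C@@H]1C[C@H]1[C@H](O)C/C=C\CCC(=O)O
F8 | step 2 | (E)-4,4-dimethoxybut-2-en-1-ol | COC(OC)/C=C/CO
F9 | step 2 | [(1R,2R)-2-(dimethoxymethyl)cyclopropyl]methanol | COC(OC)[C@@H]1C[C@H]1CO
F10 | step 2 | (1R,2R)-2-(dimethoxymethyl)cyclopropane-1-carbaldehyde | COC(OC)[C@@H]1C[C@H]1C=O
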